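## Structural features

The target is an achiral, fully aromatic 2-arylchromen-4-one. Ring A (benzene) is fused to the pyranone ring C through C4a–C8a, and ring B (phenyl) is attached at C2. Every carbon of ring A bears oxygen (5-OH, 6-OMe, 7-OH, 8-OMe), C3 carries a methoxyl, and ring B has 2'- and 5'-methoxyls and a free 4'-hydroxyl. The target has no stereocentre; the only stereocentres of the route are the adjacent C2 and C3 of a flavanone intermediate, and both are erased on dehydrogenation. Fragile features are the electron-rich, easily oxidised rings (ring A, oxygenated at C5 and C8, behaves as a masked hydroquinone), the pyranone ring, which strong nucleophiles can open at C2, and the three phenols that may only be free at the end. The real difficulty is regiochemical: hydroxyl and methoxyl must be told apart on the hexasubstituted ring A (5/7 against 6/8) and on ring B. The key step uses the fact that O1–C8a and C4–C4a are neighbouring bonds of ring A, so C8a and C4a can be the two carbons of an aryne. The C5 oxygen next to C4a polarises that aryne, and an α-methoxycinnamic acid supplies C4, C3 with its methoxyl, and C2 with ring B.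

## Logic of the disconnections

27 to 26: the benzyl–oxygen bonds at O7 and O4' are cut. Benzyl ethers leave by hydrogenolysis without touching aryl methyl ethers or the chelated 5-hydroxyl. The gain is that the two most acidic phenols stay masked through the oxidation and methylation steps. The forward step must spare the C2=C3 bond of ring C.

26 to 25: the O8–CH3 bond is cut. In 25 the C8 hydroxyl is the only phenol not locked in a hydrogen bond to C4=O, so monomethylation can be selective. The demand is exclusion of air, because 25 is a para-hydroquinone.

25 to 23: the C8–O bond is cut. C8 is the only unsubstituted carbon of ring A and lies para to the 5-hydroxyl, the site that a phenoxide offers to persulfate. This lets ring A enter the key step with hydrogen at C8, which is what leaves the aryne with oxygen on one flank only. The forward step needs the 5-hydroxyl free and every other phenol protected.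

23 to 22: the benzyl group is put back on O5. With three identical benzyl ethers in 22, the ring A precursor can be symmetric. The forward step must remove only the benzyl group peri to the carbonyl.

22 to 21: hydrogen is added across C2–C3. The flavanone is the direct product of oxa-Michael ring closure, and removing the unsaturation requirement means the C2/C3 stereocentres need no control. The forward oxidation must leave benzyl ethers intact.

21 to 10 and 18 (through 19 and 20): O1–C8a, C4–C4a and O1–C2 are cut. The first two bonds sit on adjacent carbons of ring A and therefore map onto an aryne; the third is a conjugate addition. Mapping 10 onto ring A atom by atom gives: triflate carbon to C8a, silyl carbon to C4a, flanking benzyloxy carbon to C5, methoxy carbon to C6, second benzyloxy carbon to C7, CH to C8. This matches the substitution of 21, so no structure needed correction. The gain is a convergent split into two fragments of similar size. The demands are regioselective capture of 19, acyl transfer faster than protonation, and ring closure of 20. Two refinements are made: 18 is charged as its cesium salt, and any 20 that fails to close is carried forward, since the next step converts 20 and 21 alike.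

10 to 7 to 6: the C–Si and O–S bonds are cut, then the C–Br bond. An ortho-silylaryl triflate comes from an ortho-bromophenol by O-silylation, halogen–metal exchange, silyl shift and triflation. Because 6 has a mirror plane through C1 and C4, bromination gives one isomer and only one aryne can form. The demands are clean monobromination and exchange that outruns benzylic metalation.

6 to 4 to 3 to 2 to 1: the aryl C–O bond is traced to an aryl C–CHO bond (peracid oxidation), the aldehyde to the ester through the alcohol, and the two benzyl–oxygen bonds are cut. In 1 the methoxyl flanked by two hydroxyls is already the future 6-OMe between O5 and O7. The demand is aryl rather than hydride migration in the oxidation of 4.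

18 to 15 and 16 (through 17): the alkene bond between the α- and β-carbons is cut. The C3 methoxyl is bought with 16, and the condensation joins it to the ring B aldehyde. The demand is condensation with an electron-rich aldehyde; alkene geometry is irrelevant later.

15 to 14 to 13 to 11: the aryl–CHO bond is cut (formylation para to the benzyloxy group), then the benzyl–oxygen bond, then the aryl C–O bond (peracid oxidation of the formyl group of 11). Because 11 has no oxygen at the future C4', its formyl group is turned into that oxygen and a new formyl group is introduced para to it. The demand is regioselective formylation of a 1,2,4-trioxygenated benzene.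

## Other disconnections considered

Alternative 1: The cut is O1–C8a on the open-chain diketone A1, 1-[2,4-bis(benzyloxy)-3,5-dimethoxyphenyl]-3-[2,5-dimethoxy-4-(pivaloyloxy)phenyl]-2-methoxypropane-1,3-dione. In the forward step, anodic two-electron oxidation of the enol of A1 would join the enol oxygen on the ring B side to the single C–H of ring A and give flavone A2.
- In favour: ring A enters with all four oxygens in place, so neither the persulfate oxidation nor the selective debenzylation is needed. The closure site on ring A is unambiguous. No chemical oxidant is used. A2 is two deprotections from 27, against five steps after the key step of the chosen plan; on this count the alternative is better.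
- Against: ring A of A1 is a tetraalkoxyphenyl ketone with alternating benzyl and methyl groups, so the 5/7 against 6/8 problem is only moved into a longer fragment synthesis. The electron-rich rings and benzylic ethers should oxidise at potentials close to that of the enol, so over-oxidation to quinones and benzylic oxidation are likely competitors. Ring B also has a C–H ortho to its carbonyl, so the other enol oxygen could close onto ring B and give the ring-exchanged flavone; the pivalate can only partly bias this. A direct anodic C–H/O–H closure of a diaryl diketone to a chromone has no close precedent.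
- Comparison: on structure the alternative is equal or better (complete ring A before closure). On mechanism the chosen plan is safer, since aryne insertion into cinnamic acids is an established reaction type. Overall step count should be similar, because the steps saved at the end are spent on A1.

Alternative 2: The cut is C8–C8a, with ring A grown on a preformed pyranone. The precursor is cyclobutenone A3, 2-[4-(benzyloxy)-2,5-dimethoxyphenyl]-5-(3-tert-butoxy-1-hydroxy-2-methoxy-4-oxocyclobut-2-en-1-yl)-3-methoxy-4H-pyran-4-one. Heating should open it to a dienylketene that closes by 6π-electrocyclisation onto the pyranone CH next to the ring oxygen and tautomerises to hydroquinone A4 (Moore rearrangement).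
- In favour: ring A is built in one step with all four oxygens. The C5 and C8 hydroxyls of A4 differ by chelation, so C8 methylation is straightforward, and the C7 oxygen is marked as an acid-labile tert-butyl ether. This is better than the chosen plan for the C8 oxygen, and three steps would follow the key step instead of five.
- Against: A3 requires a 5-metallated 2-aryl-3-methoxypyranone, which is prone to conjugate addition and ring opening. It must add to the correct carbonyl of a mixed methyl tert-butyl squaric ester, whose two carbonyls differ only by a remote alkoxy group; poor control would swap the C6 and C7 substituents. Thermolysis may also strip isobutene from the tert-butyl ether, and A4 is air-sensitive.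
- Comparison: the pericyclic cascade is as reliable a reaction type as the aryne insertion. The regiochemical weak point lies in making A3, whereas the chosen plan fixes regiochemistry by the symmetry of 6 and the alkoxy effect in 19. Total step count is expected to be equal or higher, because the halogenated pyranone must be made first.

Alternative 3: The cuts are the C5–O and C7–O bonds; no ring is formed. Benzyloxide would displace both fluorides of difluoroflavone A5, 2-[4-(benzyloxy)-2,5-dimethoxyphenyl]-5,7-difluoro-3,6,8-trimethoxy-4H-chromen-4-one, by SNAr to give tribenzyl ether A6.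
- In favour: C5 is ortho and C7 para to the C4 carbonyl, so both are activated. Fluorine survives the earlier flavone construction. The hydroxyl/methoxyl pattern of ring A is encoded without any selective deprotection. A6 is one hydrogenolysis from 27, the shortest endgame of all and better than the chosen plan.
- Against: each fluorine is flanked by donor groups (C7–F between two methoxyls), and the ring becomes more electron-rich after the first displacement, so the second needs forcing conditions. Under those conditions benzyloxide can add at C2 and open ring C, or demethylate aryl methyl ethers. The step builds no skeleton, so the whole flavone A5, with a pentasubstituted difluoro ring A, must be made by another ring-C construction.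
- Comparison: SNAr is as well founded as the aryne step, and the alternative is better on the final steps. It is worse on the steps before the key step and in convergence, and the double displacement on a deactivated ring is the less predictable event.

Key step: step 11

Remark on the chemistry: 21 is made and used as the racemate, because both of its stereocentres disappear in step 12; one enantiomer is drawn in its SMILES.

## Route

Step 1
Reactants: 1 methyl 3,5-dihydroxy-4-methoxybenzoate
Product: 2 methyl 3,5-bis(benzyloxy)-4-methoxybenzoate
Conditions: BnBr (2.3 equiv), K2CO3, DMF, 60 °C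
Reagents that add atoms: benzyl bromide, BrCc1ccccc1
Why: Williamson ether synthesis; both phenols are alkylated and the ester is untouched by carbonate.

Step 2
Reactants: 2 methyl 3,5-bis(benzyloxy)-4-methoxybenzoate
Product: 3 [3,5-bis(benzyloxy)-4-methoxyphenyl]methanol
Conditions: LiAlH4, THF, 0 °C to rt
Reagents that add atoms: none
Why: Hydride reduction of the ester to the primary alcohol; full reduction and reoxidation is chosen over partial reduction, which tends to over-reduce aryl esters.

Step 3
Reactants: 3 [3,5-bis(benzyloxy)-4-methoxyphenyl]methanol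
Product: 4 3,5-bis(benzyloxy)-4-methoxybenzaldehyde
Conditions: MnO2 (activated, excess), CH2Cl2, rt
Reagents that add atoms: none
Why: Selective oxidation of a benzylic alcohol to the aldehyde without over-oxidation; ethers are inert.

Step 4
Reactants: 4 3,5-bis(benzyloxy)-4-methoxybenzaldehyde
Product: 6 3,5-bis(benzyloxy)-4-methoxyphenol, via aryl formate 5 (not isolated)
Conditions: mCPBA, CH2Cl2, 0 °C to rt; then K2CO3 (0.2 equiv), MeOH, rt
Reagents that add atoms: 3-chloroperoxybenzoic acid, O=C(OO)c1cccc(Cl)c1
Why: Baeyer–Villiger (Dakin-type) oxidation; the electron-rich trialkoxyaryl group migrates in preference to hydride, and the formate is methanolysed in the same flask to the symmetric phenol.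

Step 5
Reactants: 6 3,5-bis(benzyloxy)-4-methoxyphenol
Product: 7 3,5-bis(benzyloxy)-2-bromo-4-methoxyphenol
Conditions: NBS (1.0 equiv), CH2Cl2, −78 to 0 °C
Reagents that add atoms: N-bromosuccinimide, O=C1CCC(=O)N1Br
Why: Electrophilic aromatic bromination ortho to the hydroxyl; the para position is blocked and the two ortho positions are equivalent by symmetry, so one monobromide is expected. Low temperature and one equivalent limit dibromination and oxidation to a quinone.

Step 6
Reactants: 7 3,5-bis(benzyloxy)-2-bromo-4-methoxyphenol
Product: 10 3,5-bis(benzyloxy)-4-methoxy-2-(trimethylsilyl)phenyl trifluoromethanesulfonate, via O-trimethylsilyl ether 8 (not isolated), via lithium 2-silylphenoxide 9 (not isolated)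
Conditions: HMDS, THF, 65 °C, then evaporate; n-BuLi, THF, −100 to −78 °C; Tf2O, −78 °C
Reagents that add atoms: hexamethyldisilazane, C[Si](C)(C)N[Si](C)(C)C; trifluoromethanesulfonic anhydride, O=S(=O)(OS(=O)(=O)C(F)(F)F)C(F)(F)F
Why: O-silylation, bromine–lithium exchange (faster than benzylic deprotonation at this temperature), anionic 1,3 oxygen-to-carbon silyl shift (retro-Brook rearrangement) and O-triflation of the resulting phenoxide; this is the standard sequence to ortho-silylaryl triflates.

Step 7
Reactants: 11 2,5-dimethoxybenzaldehyde
Product: 13 2,5-dimethoxyphenol, via aryl formate 12 (not isolated)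
Conditions: mCPBA, CH2Cl2, 0 °C to rt; then K2CO3 (0.2 equiv), MeOH, rt
Reagents that add atoms: 3-chloroperoxybenzoic acid, O=C(OO)c1cccc(Cl)c1
Why: Baeyer–Villiger (Dakin-type) oxidation with migration of the ortho-methoxyaryl group, then methanolysis of the formate; the former formyl carbon becomes the site of the future 4'-oxygen.

Step 8
Reactants: 13 2,5-dimethoxyphenol
Product: 14 2-(benzyloxy)-1,4-dimethoxybenzene
Conditions: BnBr, K2CO3, DMF, 50 °C
Reagents that add atoms: benzyl bromide, BrCc1ccccc1
Why: Williamson ether synthesis on the only phenol.

Step 9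
Reactants: 14 2-(benzyloxy)-1,4-dimethoxybenzene
Product: 15 4-(benzyloxy)-2,5-dimethoxybenzaldehyde
Conditions: POCl3, DMF, 0 to 70 °C; then ice–water
Reagents that add atoms: N,N-dimethylformamide, CN(C)C=O; water, O
Why: Vilsmeier–Haack formylation; attack should occur para to the benzyloxy group and ortho to a methoxyl, the position formylated in 1,2,4-trialkoxybenzenes, while the carbon between two oxygens is hindered.

Step 10
Reactants: 15 4-(benzyloxy)-2,5-dimethoxybenzaldehyde; 16 methyl methoxyacetate
Product: 18 (Z)-3-[4-(benzyloxy)-2,5-dimethoxyphenyl]-2-methoxyprop-2-enoic acid, via methyl ester 17 (not isolated)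
Conditions: 16 (3 equiv), NaOMe, MeOH–THF, 65 °C; then NaOH, H2O, 65 °C; then HCl to pH 2
Reagents that add atoms: sodium hydroxide, [Na+].[OH-]
Why: Ester-enolate aldol condensation with loss of water (Claisen-type), then saponification; the Z isomer (aryl trans to carboxyl) is the more stable one, and the geometry has no consequence for step 11.

Step 11
Reactants: 10 3,5-bis(benzyloxy)-4-methoxy-2-(trimethylsilyl)phenyl trifluoromethanesulfonate; 18 (Z)-3-[4-(benzyloxy)-2,5-dimethoxyphenyl]-2-methoxyprop-2-enoic acid
Product: 21 trans-5,7-bis(benzyloxy)-2-[4-(benzyloxy)-2,5-dimethoxyphenyl]-3,6-dimethoxychroman-4-one (racemic), via aryne 19 (not isolated), via hydroxychalcone 20 (not isolated)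
Conditions: 10 (1.5 equiv), 18 premixed with CsF (4 equiv), THF, 125 °C, sealed tube
Reagents that add atoms: none
Why: Fluoride attacks silicon of 10 and triflate leaves to give aryne 19; the cesium carboxylate of 18 adds to the aryne carbon remote from the flanking benzyloxy group (future C8a), so that the aryl anion develops at the carbon next to that oxygen (future C4a), where it is stabilised inductively. This anion attacks the adjacent ester carbonyl through a four-membered transition state, an anionic 1,3 oxygen-to-carbon acyl shift that forms C4a–C4 and frees the phenoxide of 20. The phenoxide closes ring C by 6-endo-trig oxa-Michael addition to the α-methoxy enone (O1–C2), and protonation of the enolate gives 21. The closest known reaction type is the insertion of arynes into the C–O bond of carboxylic acids, which with cinnamic acids gives flavanones under the same fluoride conditions. The C2 and C3 stereocentres arise in the reversible oxa-Michael addition and enolate protonation, so thermodynamic control should place aryl and methoxyl both equatorial (trans); no enantiocontrol is needed because both centres are erased in step 12. The step needs regioselective aryne capture, secured by the C5 benzyloxy group and by the symmetric origin of 10, which allows only one aryne. It also needs acyl transfer to outrun protonation of the aryl anion, which is favoured by THF at high temperature and by charging 18 as its salt, and capture by carboxylate rather than by the enol-ether double bond. Any 20 that does not close is not lost, because step 12 converts 20 and 21 to the same flavone.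

Step 12
Reactants: 21 trans-5,7-bis(benzyloxy)-2-[4-(benzyloxy)-2,5-dimethoxyphenyl]-3,6-dimethoxychroman-4-one
Product: 22 5,7-bis(benzyloxy)-2-[4-(benzyloxy)-2,5-dimethoxyphenyl]-3,6-dimethoxy-4H-chromen-4-one
Conditions: I2 (0.2 equiv), DMSO, 120 °C
Reagents that add atoms: none
Why: Iodine-mediated dehydrogenation of a flavanone: iodination of the enol at C3 and loss of HI across C2–C3, with DMSO reoxidising HI; catalytic iodine limits ring iodination. Both stereocentres are erased, and any 5-O-benzyl lost here would only anticipate step 13.

Step 13
Reactants: 22 5,7-bis(benzyloxy)-2-[4-(benzyloxy)-2,5-dimethoxyphenyl]-3,6-dimethoxy-4H-chromen-4-one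
Product: 23 7-(benzyloxy)-2-[4-(benzyloxy)-2,5-dimethoxyphenyl]-5-hydroxy-3,6-dimethoxy-4H-chromen-4-one
Conditions: MgBr2·OEt2 (3 equiv), toluene–Et2O, 80 °C; then dilute HCl
Reagents that add atoms: none
Why: Chelation-controlled Lewis-acid dealkylation: magnesium bridges C4=O and O5 in a six-membered chelate and bromide removes the benzyl group by SN2. The 7-O- and 4'-O-benzyl ethers cannot chelate, and the 3-methoxyl offers only a five-membered chelate and a much poorer methyl electrophile.

Step 14
Reactants: 23 7-(benzyloxy)-2-[4-(benzyloxy)-2,5-dimethoxyphenyl]-5-hydroxy-3,6-dimethoxy-4H-chromen-4-one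
Product: 25 7-(benzyloxy)-2-[4-(benzyloxy)-2,5-dimethoxyphenyl]-5,8-dihydroxy-3,6-dimethoxy-4H-chromen-4-one, via aryl sulfate 24 (not isolated)
Conditions: K2S2O8, KOH, H2O–pyridine, 15 °C to rt; then HCl, Na2SO3, H2O, 85 °C
Reagents that add atoms: potassium peroxodisulfate, [K+].[K+].[O-]S(=O)(=O)OOS(=O)(=O)[O-]
Why: Elbs persulfate oxidation: the 5-phenoxide attacks a peroxide oxygen through its para carbon C8, the only free carbon of ring A, and acid hydrolysis cleaves the aryl sulfate. Ring B has no free phenol and should not react, sulfite protects the hydroquinone from air, and unreacted 23 is recovered before hydrolysis.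

Step 15
Reactants: 25 7-(benzyloxy)-2-[4-(benzyloxy)-2,5-dimethoxyphenyl]-5,8-dihydroxy-3,6-dimethoxy-4H-chromen-4-one
Product: 26 7-(benzyloxy)-2-[4-(benzyloxy)-2,5-dimethoxyphenyl]-5-hydroxy-3,6,8-trimethoxy-4H-chromen-4-one
Conditions: MeI (1.2 equiv), K2CO3, acetone, 40 °C, under argon
Reagents that add atoms: iodomethane, CI
Why: Williamson methylation under mild base; the C8 hydroxyl is free, whereas the C5 hydroxyl is held in a hydrogen bond to C4=O and is far less nucleophilic.

Step 16
Reactants: 26 7-(benzyloxy)-2-[4-(benzyloxy)-2,5-dimethoxyphenyl]-5-hydroxy-3,6,8-trimethoxy-4H-chromen-4-one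
Product: 27 5,7-dihydroxy-2-(4-hydroxy-2,5-dimethoxyphenyl)-3,6,8-trimethoxy-4H-chromen-4-one
Conditions: H2 (1 atm), Pd/C (10% palladium on carbon), EtOAc–MeOH, rt
Reagents that add atoms: none
Why: Catalytic hydrogenolysis of the two benzyl aryl ethers; the chromone double bond and the methyl ethers are not reduced at ambient pressure and temperature.

## Compound list

1 | methyl 3,5-dihydroxy-4-methoxybenzoate | COC(=O)c1cc(O)c(OC)c(O)c1 | starting material
2 | methyl 3,5-bis(benzyloxy)-4-methoxybenzoate | COC(=O)c1cc(OCc2ccccc2)c(OC)c(OCc2ccccc2)c1 | intermediate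
3 | [3,5-bis(benzyloxy)-4-methoxyphenyl]methanol | COc1c(OCc2ccccc2)cc(CO)cc1OCc1ccccc1 | intermediate
4 | 3,5-bis(benzyloxy)-4-methoxybenzaldehyde | COc1c(OCc2ccccc2)cc(C=O)cc1OCc1ccccc1 | intermediate
5 | 3,5-bis(benzyloxy)-4-methoxyphenyl formate | COc1c(OCc2ccccc2)cc(OC=O)cc1OCc1ccccc1 | intermediate (not isolated)
6 | 3,5-bis(benzyloxy)-4-methoxyphenol | COc1c(OCc2ccccc2)cc(O)cc1OCc1ccccc1 | intermediate
7 | 3,5-bis(benzyloxy)-2-bromo-4-methoxyphenol | COc1c(OCc2ccccc2)cc(O)c(Br)c1OCc1ccccc1 | intermediate
8 | [3,5-bis(benzyloxy)-2-bromo-4-methoxyphenoxy]trimethylsilane | COc1c(OCc2ccccc2)cc(O[Si](C)(C)C)c(Br)c1OCc1ccccc1 | intermediate (not isolated)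
9 | lithium 3,5-bis(benzyloxy)-4-methoxy-2-(trimethylsilyl)phenoxide | [Li+].COc1c(OCc2ccccc2)cc([O-])c([Si](C)(C)C)c1OCc1ccccc1 | intermediate (not isolated)
10 | 3,5-bis(benzyloxy)-4-methoxy-2-(trimethylsilyl)phenyl trifluoromethanesulfonate | COc1c(OCc2ccccc2)cc(OS(=O)(=O)C(F)(F)F)c([Si](C)(C)C)c1OCc1ccccc1 | intermediate
11 | 2,5-dimethoxybenzaldehyde | COc1ccc(OC)c(C=O)c1 | starting material
12 | 2,5-dimethoxyphenyl formate | COc1ccc(OC)c(OC=O)c1 | intermediate (not isolated)
13 | 2,5-dimethoxyphenol | COc1ccc(OC)c(O)c1 | intermediate
14 | 2-(benzyloxy)-1,4-dimethoxybenzene | COc1ccc(OC)c(OCc2ccccc2)c1 | intermediate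
15 | 4-(benzyloxy)-2,5-dimethoxybenzaldehyde | COc1cc(OCc2ccccc2)c(OC)cc1C=O | intermediate
16 | methyl methoxyacetate | COCC(=O)OC | starting material
17 | methyl (Z)-3-[4-(benzyloxy)-2,5-dimethoxyphenyl]-2-methoxyprop-2-enoate | CO/C(=C\c1cc(OC)c(OCc2ccccc2)cc1OC)C(=O)OC | intermediate (not isolated)
18 | (Z)-3-[4-(benzyloxy)-2,5-dimethoxyphenyl]-2-methoxyprop-2-enoic acid | CO/C(=C\c1cc(OC)c(OCc2ccccc2)cc1OC)C(=O)O | intermediate
19 | 3,5-bis(benzyloxy)-4-methoxybenzyne (triple bond between the former triflate and silyl carbons) | COC1=C(OCc2ccccc2)C#CC=C1OCc1ccccc1 | intermediate (not isolated)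
20 | (Z)-1-[2,4-bis(benzyloxy)-6-hydroxy-3-methoxyphenyl]-3-[4-(benzyloxy)-2,5-dimethoxyphenyl]-2-methoxyprop-2-en-1-one (formed as its cesium phenoxide) | CO/C(=C\c1cc(OC)c(OCc2ccccc2)cc1OC)C(=O)c1c(O)cc(OCc2ccccc2)c(OC)c1OCc1ccccc1 | intermediate (not isolated)
21 | trans-5,7-bis(benzyloxy)-2-[4-(benzyloxy)-2,5-dimethoxyphenyl]-3,6-dimethoxychroman-4-one (racemic; 2S,3S enantiomer drawn) | CO[C@@H]1C(=O)c2c(OCc3ccccc3)c(OC)c(OCc3ccccc3)cc2O[C@H]1c1cc(OC)c(OCc2ccccc2)cc1OC | intermediate
22 | 5,7-bis(benzyloxy)-2-[4-(benzyloxy)-2,5-dimethoxyphenyl]-3,6-dimethoxy-4H-chromen-4-one | COc1cc(-c2oc3cc(OCc4ccccc4)c(OC)c(OCc4ccccc4)c3c(=O)c2OC)c(OC)cc1OCc1ccccc1 | intermediate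
23 | 7-(benzyloxy)-2-[4-(benzyloxy)-2,5-dimethoxyphenyl]-5-hydroxy-3,6-dimethoxy-4H-chromen-4-one | COc1cc(-c2oc3cc(OCc4ccccc4)c(OC)c(O)c3c(=O)c2OC)c(OC)cc1OCc1ccccc1 | intermediate
24 | potassium 7-(benzyloxy)-2-[4-(benzyloxy)-2,5-dimethoxyphenyl]-5-hydroxy-3,6-dimethoxy-4-oxo-4H-chromen-8-yl sulfate | COc1cc(-c2oc3c(OS(=O)(=O)[O-])c(OCc4ccccc4)c(OC)c(O)c3c(=O)c2OC)c(OC)cc1OCc1ccccc1.[K+] | intermediate (not isolated)
25 | 7-(benzyloxy)-2-[4-(benzyloxy)-2,5-dimethoxyphenyl]-5,8-dihydroxy-3,6-dimethoxy-4H-chromen-4-one | COc1cc(-c2oc3c(O)c(OCc4ccccc4)c(OC)c(O)c3c(=O)c2OC)c(OC)cc1OCc1ccccc1 | intermediate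
26 | 7-(benzyloxy)-2-[4-(benzyloxy)-2,5-dimethoxyphenyl]-5-hydroxy-3,6,8-trimethoxy-4H-chromen-4-one | COc1cc(-c2oc3c(OC)c(OCc4ccccc4)c(OC)c(O)c3c(=O)c2OC)c(OC)cc1OCc1ccccc1 | intermediate
27 | 5,7-dihydroxy-2-(4-hydroxy-2,5-dimethoxyphenyl)-3,6,8-trimethoxy-4H-chromen-4-one (5,7,4'-trihydroxy-3,6,8,2',5'-pentamethoxyflavone) | COc1cc(-c2oc3c(OC)c(O)c(OC)c(O)c3c(=O)c2OC)c(OC)cc1O | target

## Step count and least certain steps

Total: 16 steps. Longest linear sequence: 12 steps (steps 1 to 6, then 11 to 16); the ring B branch is 4 steps (7 to 10).

Step 11 (key step). The most likely failure is protonation of the aryl anion before the acyl shift, which stops the sequence at simple O-arylation of the acid. Also possible are [2+2] capture of the aryne by the electron-rich enol-ether double bond and erosion of regioselectivity by the crowded substitution around the aryne. Incomplete ring closure is harmless. Fallback, from 7 and 15, rejoining at 22: treatment of 7 with n-BuLi (2.1 equiv, THF, −78 °C; phenoxide formation and bromine–lithium exchange) and acylation with N,2-dimethoxy-N-methylacetamide should give 1-[2,4-bis(benzyloxy)-6-hydroxy-3-methoxyphenyl]-2-methoxyethan-1-one F1. Claisen–Schmidt condensation of F1 with 15 (KOH, EtOH, rt) would give 20, in part already closed to 21, and the conditions of step 12 turn this material into 22.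

Step 14. Attack of persulfate on the chelated, hindered phenoxide may be slow, so conversion may be low, and the product hydroquinone can be over-oxidised to the quinone. The hot acid used to cleave the sulfate may also start to remove benzyl groups. Fallback, from 23, rejoining at 26: bromination para to the free hydroxyl (NBS, CH2Cl2–DMF, 0 °C) should give 7-(benzyloxy)-2-[4-(benzyloxy)-2,5-dimethoxyphenyl]-8-bromo-5-hydroxy-3,6-dimethoxy-4H-chromen-4-one F2. Copper-mediated Ullmann-type methoxylation of F2 (NaOMe, CuBr, DMF–MeOH, 110 °C) would give 26 directly, bypassing 25.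

Step 13. Selectivity may be lost through slow cleavage of the 7-O-benzyl ether or demethylation at O3 by chelation to the 3-methoxyl and the carbonyl. Fallback, from 22, rejoining at 23: hydrogenolysis of all three benzyl ethers (H2, Pd/C, EtOAc–MeOH) should give 5,7-dihydroxy-2-(4-hydroxy-2,5-dimethoxyphenyl)-3,6-dimethoxy-4H-chromen-4-one F3. Benzylation of F3 with BnBr (2.1 equiv) and K2CO3 in acetone is expected to alkylate the 7- and 4'-hydroxyls and leave the chelated 5-hydroxyl, giving 23.

Step 10. The electron-rich aldehyde may condense sluggishly under reversible alkoxide conditions, so that self-condensation of 16 and disproportionation of 15 take over. Fallback, from 15, rejoining at 18: Horner–Wadsworth–Emmons olefination with methyl 2-(dimethoxyphosphoryl)-2-methoxyacetate (NaH, THF, 0 °C to rt) should give 17 together with methyl (E)-3-[4-(benzyloxy)-2,5-dimethoxyphenyl]-2-methoxyprop-2-enoate F4. Saponification (LiOH, THF–H2O) would give 18 together with (E)-3-[4-(benzyloxy)-2,5-dimethoxyphenyl]-2-methoxyprop-2-enoic acid F5. The mixture can be used in step 11, since both geometries lead to the same 21.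

Step 6. The silyl shift may be incomplete, the aryllithium may be protonated, or benzylic metalation with Wittig rearrangement of a benzyl ether may compete. Fallback, from 6, rejoining at 10 and replacing steps 5 and 6: carbamoylation with isopropyl isocyanate (Et3N, CH2Cl2) should give 3,5-bis(benzyloxy)-4-methoxyphenyl N-isopropylcarbamate F6. In-situ N-silylation (TBSOTf, TMEDA), carbamate-directed ortho-lithiation (n-BuLi, −78 °C) and TMSCl quench would give 3,5-bis(benzyloxy)-4-methoxy-2-(trimethylsilyl)phenyl N-isopropylcarbamate F7. Cleavage of the carbamate with Et2NH and DBU in MeCN, followed by N-phenylbis(trifluoromethanesulfonimide) in the same flask, would give 10.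

## Further compounds

F1 | step 11 | 1-[2,4-bis(benzyloxy)-6-hydroxy-3-methoxyphenyl]-2-methoxyethan-1-one | COCC(=O)c1c(O)cc(OCc2ccccc2)c(OC)c1OCc1ccccc1
F2 | step 14 | 7-(benzyloxy)-2-[4-(benzyloxy)-2,5-dimethoxyphenyl]-8-bromo-5-hydroxy-3,6-dimethoxy-4H-chromen-4-one | COc1cc(-c2oc3c(Br)c(OCc4ccccc4)c(OC)c(O)c3c(=O)c2OC)c(OC)cc1OCc1ccccc1
F3 | step 13 | 5,7-dihydroxy-2-(4-hydroxy-2,5-dimethoxyphenyl)-3,6-dimethoxy-4H-chromen-4-one | COc1cc(-c2oc3cc(O)c(OC)c(O)c3c(=O)c2OC)c(OC)cc1O
F4 | step 10 | methyl (E)-3-[4-(benzyloxy)-2,5-dimethoxyphenyl]-2-methoxyprop-2-enoate | CO/C(=C/c1cc(OC)c(OCc2ccccc2)cc1OC)C(=O)OC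
F5 | step 10 | (E)-3-[4-(benzyloxy)-2,5-dimethoxyphenyl]-2-methoxyprop-2-enoic acid | CO/C(=C/c1cc(OC)c(OCc2ccccc2)cc1OC)C(=O)O
F6 | step 6 | 3,5-bis(benzyloxy)-4-methoxyphenyl N-isopropylcarbamate | CC(C)NC(=O)Oc1cc(OCc2ccccc2)c(OC)c(OCc2ccccc2)c1
F7 | step 6 | 3,5-bis(benzyloxy)-4-methoxy-2-(trimethylsilyl)phenyl N-isopropylcarbamate | CC(C)NC(=O)Oc1cc(OCc2ccccc2)c(OC)c(OCc2ccccc2)c1[Si](C)(C)C
A1 | alternative 1 | 1-[2,4-bis(benzyloxy)-3,5-dimethoxyphenyl]-3-[2,5-dimethoxy-4-(pivaloyloxy)phenyl]-2-methoxypropane-1,3-dione | COc1cc(C(=O)C(OC)C(=O)c2cc(OC)c(OCc3ccccc3)c(OC)c2OCc2ccccc2)c(OC)cc1OC(=O)C(C)(C)C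
A2 | alternative 1 | 5,7-bis(benzyloxy)-2-[2,5-dimethoxy-4-(pivaloyloxy)phenyl]-3,6,8-trimethoxy-4H-chromen-4-one | COc1cc(-c2oc3c(OC)c(OCc4ccccc4)c(OC)c(OCc4ccccc4)c3c(=O)c2OC)c(OC)cc1OC(=O)C(C)(C)C
A3 | alternative 2 | 2-[4-(benzyloxy)-2,5-dimethoxyphenyl]-5-(3-tert-butoxy-1-hydroxy-2-methoxy-4-oxocyclobut-2-en-1-yl)-3-methoxy-4H-pyran-4-one (racemic) | COc1cc(-c2occ(C3(O)C(OC)=C(OC(C)(C)C)C3=O)c(=O)c2OC)c(OC)cc1OCc1ccccc1
A4 | alternative 2 | 2-[4-(benzyloxy)-2,5-dimethoxyphenyl]-7-tert-butoxy-5,8-dihydroxy-3,6-dimethoxy-4H-chromen-4-one | COc1cc(-c2oc3c(O)c(OC(C)(C)C)c(OC)c(O)c3c(=O)c2OC)c(OC)cc1OCc1ccccc1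
A5 | alternative 3 | 2-[4-(benzyloxy)-2,5-dimethoxyphenyl]-5,7-difluoro-3,6,8-trimethoxy-4H-chromen-4-one | COc1cc(-c2oc3c(OC)c(F)c(OC)c(F)c3c(=O)c2OC)c(OC)cc1OCc1ccccc1
A6 | alternative 3 | 5,7-bis(benzyloxy)-2-[4-(benzyloxy)-2,5-dimethoxyphenyl]-3,6,8-trimethoxy-4H-chromen-4-one | COc1cc(-c2oc3c(OC)c(OCc4ccccc4)c(OC)c(OCc4ccccc4)c3c(=O)c2OC)c(OC)cc1OCc1ccccc1
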